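The route rests on disconnecting the bond between the methyl-bearing ring-fusion carbon (C1, daucane numbering) and the adjacent acyloxy-bearing carbon of the seven-membered ring (C10). It exploits the aldol relationship between the C2 oxygen of the five-membered ring and the C10 carbinol across quaternary C1. A SmI2-mediated Reformatsky-type aldol closes the cycloheptene in one operation and sets the C1 quaternary centre, the cis ring fusion and C10. The precursor is a monocyclic tertiary α-bromo cyclopentanone carrying an acetonide-bridged C4/C6 diol and a (Z)-enal chain, assembled from (R)-4-silyloxycyclopentenone by cuprate addition–aldol trapping, isopropyl addition and ring-closing metathesis. Directed epoxidation, angeloylation and directed C2 reduction complete the target.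

Key step: step 11

Remark on the chemistry (assumption): all compounds keep the daucane locants of the target (C1 = methyl-bearing ring-fusion carbon; C2 = CHOH and C3 = CH2 of the five-membered ring; C4 = C(OH)(isopropyl); C5 = ring-fusion CH; C6 = acyloxy CH next to C5; C7 = CH2; C8 = C(CH3) and C9 = CH of the epoxide; C10 = acyloxy CH next to C1); β is the face of the five-membered ring from which the C5–C6 bond leaves and α the opposite face; 3-methylbut-3-enal is assumed not to be storable and is made fresh.

Step 1
Reactants: 1 3-methylbut-3-en-1-ol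
Product: 2 3-methylbut-3-enal
Conditions: Dess–Martin periodinane, pyridine, CH2Cl2, 0 °C; cold filtered solution used at once
Reagents that add atoms: none
Why: Dess–Martin oxidation under pyridine buffering converts the homoallylic primary alcohol into the β,γ-unsaturated aldehyde under neutral conditions, which should prevent migration of the double bond into conjugation.

Step 2
Reactants: 3 (R)-4-[(tert-butyldimethylsilyl)oxy]cyclopent-2-en-1-one; 2 3-methylbut-3-enal
Product: 5 (2S,3R,4R)-4-[(tert-butyldimethylsilyl)oxy]-2-[(1S)-1-hydroxy-3-methylbut-3-en-1-yl]-3-methylcyclopentan-1-one, via lithium enolate 4 (not isolated)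
Conditions: MeLi (2 equiv), CuI (copper monoiodide, 1 equiv), Et2O, −20 °C; 3, −78 °C; then 2, THF, −78 °C; aq. NH4Cl
Reagents that add atoms: methyllithium, C[Li] (delivered as lithium dimethylcuprate, [Li+].C[Cu-]C)
Why: Three-component conjugate addition–aldol coupling: the cuprate methyl adds to C1 anti to the C2 silyloxy group, and enolate 4 adds to aldehyde 2 at C5 anti to the new methyl through a Zimmerman–Traxler chair (E-configured ring enolate, aldehyde residue equatorial), which should give the 5,6-anti aldol with the 6S carbinol as the main isomer.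

Step 3
Reactants: 5 (2S,3R,4R)-4-[(tert-butyldimethylsilyl)oxy]-2-[(1S)-1-hydroxy-3-methylbut-3-en-1-yl]-3-methylcyclopentan-1-one
Product: 6 (1R,2S,3R,4R)-4-[(tert-butyldimethylsilyl)oxy]-2-[(1S)-1-hydroxy-3-methylbut-3-en-1-yl]-3-methyl-1-(propan-2-yl)cyclopentan-1-ol
Conditions: i-PrMgCl, anhydrous CeCl3, THF, −78 °C → −40 °C; aq. NH4Cl
Reagents that add atoms: isopropylmagnesium chloride, CC(C)[Mg]Cl
Why: 1,2-Addition of the organocerium reagent (non-basic, so neither enolisation nor retro-aldol cleavage is expected) should occur on the C4 face opposite to the C5 side chain and its chelated C6 alkoxide, placing the new tertiary hydroxyl cis to the side chain (4R).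

Step 4
Reactants: 6 (1R,2S,3R,4R)-4-[(tert-butyldimethylsilyl)oxy]-2-[(1S)-1-hydroxy-3-methylbut-3-en-1-yl]-3-methyl-1-(propan-2-yl)cyclopentan-1-ol
Product: 7 (1S)-1-{(1S,2R,4R,5R)-4-[(tert-butyldimethylsilyl)oxy]-2-hydroxy-5-methyl-2-(propan-2-yl)cyclopentyl}-3-methylbut-3-en-1-yl prop-2-enoate
Conditions: acryloyl chloride, i-Pr2NEt, CH2Cl2, −78 °C → 0 °C
Reagents that add atoms: acryloyl chloride, C=CC(=O)Cl
Why: O-Acylation with an acyl chloride and a hindered amine base is selective for the secondary C6 hydroxyl because the tertiary C4 hydroxyl is far more hindered.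

Step 5
Reactants: 7 (1S)-1-{(1S,2R,4R,5R)-4-[(tert-butyldimethylsilyl)oxy]-2-hydroxy-5-methyl-2-(propan-2-yl)cyclopentyl}-3-methylbut-3-en-1-yl prop-2-enoate
Product: 8 (6S)-6-{(1S,2R,4R,5R)-4-[(tert-butyldimethylsilyl)oxy]-2-hydroxy-5-methyl-2-(propan-2-yl)cyclopentyl}-4-methyl-5,6-dihydro-2H-pyran-2-one
Conditions: second-generation Grubbs catalyst (5 mol %), toluene, 80 °C
Reagents that add atoms: none
Why: Ring-closing metathesis of the acrylate with the 1,1-disubstituted alkene forms the 4-methyl-5,6-dihydropyran-2-one, whose six-membered ring fixes the C8=C9 double bond in the Z geometry.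

Step 6
Reactants: 8 (6S)-6-{(1S,2R,4R,5R)-4-[(tert-butyldimethylsilyl)oxy]-2-hydroxy-5-methyl-2-(propan-2-yl)cyclopentyl}-4-methyl-5,6-dihydro-2H-pyran-2-one
Product: 9 (2Z,5S)-5-{(1S,2R,4R,5R)-4-[(tert-butyldimethylsilyl)oxy]-2-hydroxy-5-methyl-2-(propan-2-yl)cyclopentyl}-3-methylpent-2-ene-1,5-diol
Conditions: i-Bu2AlH (5 equiv), CH2Cl2, −78 °C → 0 °C; aq. Rochelle salt
Reagents that add atoms: none
Why: 1,2-Reduction of the unsaturated lactone with excess aluminium hydride gives the (Z)-allylic alcohol and frees the C6 hydroxyl without touching the double-bond geometry or the silyl ether.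

Step 7
Reactants: 9 (2Z,5S)-5-{(1S,2R,4R,5R)-4-[(tert-butyldimethylsilyl)oxy]-2-hydroxy-5-methyl-2-(propan-2-yl)cyclopentyl}-3-methylpent-2-ene-1,5-diol
Product: 10 4,6-O-isopropylidene acetal of 9 (2β-silyloxy; free primary 10-hydroxyl; Z alkene)
Conditions: 2,2-dimethoxypropane, PPTS (cat.), CH2Cl2, rt; aq. NaHCO3
Reagents that add atoms: 2,2-dimethoxypropane, COC(C)(C)OC
Why: Acid-catalysed acetalisation under thermodynamic control selects the six-membered 1,3-dioxane across the C4/C6 diol, which shields the C6 carbinol from the later oxidation and removes both hydroxyl protons near the future enolate, while a mixed ketal at the primary alcohol is lost on aqueous work-up.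

Step 8
Reactants: 10 4,6-O-isopropylidene acetal of 9
Product: 11 acetonide diol (10 without the silyl group; free 2β-hydroxyl and 10-hydroxyl)
Conditions: Bu4NF, THF, 0 °C → rt
Reagents that add atoms: none
Why: Fluoride-mediated desilylation frees the C2 hydroxyl while the acetonide is inert.

Step 9
Reactants: 11 acetonide diol
Product: 12 acetonide keto enal (C2 ketone; C10 (Z)-enal; 1α-methyl)
Conditions: Dess–Martin periodinane (2.5 equiv), pyridine, CH2Cl2, 0 °C → rt
Reagents that add atoms: none
Why: Double Dess–Martin oxidation gives the C2 ketone and the (Z)-enal in one operation under buffered neutral conditions, which should preserve the Z geometry; the configuration at C1 no longer matters.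

Step 10
Reactants: 12 acetonide keto enal
Product: 13 1-bromo derivative of 12 (tertiary α-bromo ketone; C1 configuration not controlled)
Conditions: NBS (1.05 equiv), NH4OAc (10 mol %), Et2O, rt, dark
Reagents that add atoms: N-bromosuccinimide, O=C1CCC(=O)N1Br
Why: Ammonium acetate catalysed α-bromination with NBS runs through the enol and should favour the more substituted C1 (the C3 methylene is neopentyl and its enol is less substituted), the electron-poor enal alkene being inert; the new C1 stereocentre is formed without control and is erased in the next step.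

Step 11
Reactants: 13 1-bromo derivative of 12
Product: 15 (1R,4R,5S,6S,10S)-10-hydroxy-4,6-(isopropylidenedioxy)dauc-8-en-2-one, via samarium enolate 14 (not isolated)
Conditions: SmI2 (2.5 equiv, slow addition), THF, −78 °C; aq. NH4Cl
Reagents that add atoms: none
Why: Two single-electron transfers from SmI2 cleave the tertiary C1–Br bond and give the trivalent samarium enolate 14 regiospecifically across C1–C2 without base, so C3 is never deprotonated and the β-oxygen at C4 cannot be eliminated; the enolate carbon C1 then adds to the C10 aldehyde of the tethered (Z)-enal. The closest known reaction type is the SmI2-promoted intramolecular Reformatsky-type aldol cyclisation of α-bromo ketones onto aldehydes, which is established for seven- to nine-membered carbocycles. The seven-membered ring closes in the 7-(enolexo)-exo-trig mode, the (Z)-C8=C9 bond and the dioxane holding C10 within reach of C1. C1 is set by the tether: the three-atom chain from C6, fixed on the same face as the C5–C6 bond, can reach only that face of the planar enolate, which gives the cis ring fusion (C1 methyl and H-5 cis). C10 is set in a closed transition state in which samarium bridges the enolate oxygen and the aldehyde oxygen, C9 lies anti to the C1 methyl and the aldehyde hydrogen points towards C5, so the new hydroxyl should be placed trans to the C1 methyl (10S in 15). The step needs C–Br reduction to outrun reduction of the enal and 1,2-addition to outrun 1,4-addition; the far faster electron transfer to α-bromo ketones at −78 °C, the oxophilic samarium enolate and the fully substituted β-carbon C8 (1,4-attack would create two adjacent quaternary centres) secure both.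

Step 12
Reactants: 15 (1R,4R,5S,6S,10S)-10-hydroxy-4,6-(isopropylidenedioxy)dauc-8-en-2-one
Product: 16 (1R,4R,5S,6S,10S)-4,6,10-trihydroxydauc-8-en-2-one
Conditions: AcOH/THF/H2O (3:1:1), 35 °C
Reagents that add atoms: none
Why: Mild aqueous acid hydrolyses the strained 1,3-dioxane (it contains the tertiary C4 carbinol) and should not dehydrate the β-hydroxy ketone units.

Step 13
Reactants: 16 (1R,4R,5S,6S,10S)-4,6,10-trihydroxydauc-8-en-2-one
Product: 17 (1R,4R,5S,6S,8S,9R,10R)-8,9-epoxy-4,6,10-trihydroxydaucan-2-one
Conditions: VO(acac)2 (5 mol %), t-BuOOH, CH2Cl2, 0 °C → rt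
Reagents that add atoms: tert-butyl hydroperoxide, CC(C)(C)OO
Why: Vanadium-catalysed hydroxyl-directed epoxidation delivers oxygen to the C8=C9 face syn to the allylic C10 hydroxyl (strongly cis-selective for cycloheptenols), setting C8 and C9, while the homoallylic C6 hydroxyl on the opposite face directs far more slowly.

Step 14
Reactants: 17 (1R,4R,5S,6S,8S,9R,10R)-8,9-epoxy-4,6,10-trihydroxydaucan-2-one; 18 angelic acid (used in excess; two equivalents are incorporated, one at O6 and one at O10)
Product: 20 (1R,4R,5S,6S,8S,9R,10R)-8,9-epoxy-4-hydroxy-2-oxodaucane-6,10-diyl bis[(Z)-2-methylbut-2-enoate], via mixed anhydride 19 (not isolated)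
Conditions: 18 (5 equiv), 2,4,6-trichlorobenzoyl chloride (5 equiv), Et3N (6 equiv), toluene, rt; then 17, toluene, 75 °C
Reagents that add atoms: angelic acid (the second equivalent of 18, which supplies the second angeloyl group), C/C=C(/C)C(=O)O
Why: Yamaguchi-type esterification through the preformed mixed anhydride 19 without a nucleophilic catalyst is a known way to acylate hindered secondary alcohols with angelic acid without isomerisation to the tiglate; with the anhydride in excess both secondary hydroxyls (C6 and C10) each take up one angeloyl group, the tertiary C4 hydroxyl does not react, and the quaternary C1 blocks β-elimination of the C10 ester.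

Step 15
Reactants: 20 (1R,4R,5S,6S,8S,9R,10R)-8,9-epoxy-4-hydroxy-2-oxodaucane-6,10-diyl bis[(Z)-2-methylbut-2-enoate]
Product: 21 (1S,2S,4R,5S,6S,8S,9R,10R)-8,9-epoxy-2,4-dihydroxydaucane-6,10-diyl bis[(Z)-2-methylbut-2-enoate]
Conditions: Me4NBH(OAc)3, MeCN/AcOH (1:1), −30 °C
Reagents that add atoms: none
Why: Evans–Saksena reduction: the tertiary C4 hydroxyl binds boron and delivers hydride to the same (β) face of the C2 ketone, which should give the 2,4-trans diol (2S) and leave the esters and the epoxide untouched.

Compound list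
1 | 3-methylbut-3-en-1-ol | C=C(C)CCO | starting material
2 | 3-methylbut-3-enal | C=C(C)CC=O | intermediate
3 | (R)-4-[(tert-butyldimethylsilyl)oxy]cyclopent-2-en-1-one | O=C1C=C[C@H](O[Si](C)(C)C(C)(C)C)C1 | starting material
4 | lithium (3R,4R)-4-[(tert-butyldimethylsilyl)oxy]-3-methylcyclopent-1-en-1-olate | [Li+].[O-]C1=C[C@@H](C)[C@H](O[Si](C)(C)C(C)(C)C)C1 | intermediate
5 | (2S,3R,4R)-4-[(tert-butyldimethylsilyl)oxy]-2-[(1S)-1-hydroxy-3-methylbut-3-en-1-yl]-3-methylcyclopentan-1-one | O[C@@H](CC(C)=C)[C@H]1C(=O)C[C@@H](O[Si](C)(C)C(C)(C)C)[C@@H]1C | intermediate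
6 | (1R,2S,3R,4R)-4-[(tert-butyldimethylsilyl)oxy]-2-[(1S)-1-hydroxy-3-methylbut-3-en-1-yl]-3-methyl-1-(propan-2-yl)cyclopentan-1-ol | O[C@@H](CC(C)=C)[C@H]1[C@](O)(C(C)C)C[C@@H](O[Si](C)(C)C(C)(C)C)[C@@H]1C | intermediate
7 | (1S)-1-{(1S,2R,4R,5R)-4-[(tert-butyldimethylsilyl)oxy]-2-hydroxy-5-methyl-2-(propan-2-yl)cyclopentyl}-3-methylbut-3-en-1-yl prop-2-enoate | C=CC(=O)O[C@@H](CC(C)=C)[C@H]1[C@](O)(C(C)C)C[C@@H](O[Si](C)(C)C(C)(C)C)[C@@H]1C | intermediate
8 | (6S)-6-{(1S,2R,4R,5R)-4-[(tert-butyldimethylsilyl)oxy]-2-hydroxy-5-methyl-2-(propan-2-yl)cyclopentyl}-4-methyl-5,6-dihydro-2H-pyran-2-one | O=C2C=C(C)C[C@H](O2)[C@H]1[C@](O)(C(C)C)C[C@@H](O[Si](C)(C)C(C)(C)C)[C@@H]1C | intermediate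
9 | (2Z,5S)-5-{(1S,2R,4R,5R)-4-[(tert-butyldimethylsilyl)oxy]-2-hydroxy-5-methyl-2-(propan-2-yl)cyclopentyl}-3-methylpent-2-ene-1,5-diol | O[C@@H](C/C(C)=C\CO)[C@H]1[C@](O)(C(C)C)C[C@@H](O[Si](C)(C)C(C)(C)C)[C@@H]1C | intermediate
10 | 4,6-O-isopropylidene acetal of 9 (2,2-dimethyl-1,3-dioxane across O4 and O6, cis-fused to the cyclopentane; 2β-silyloxy; free 10-hydroxyl; Z alkene) | CC1(C)O[C@@H](C/C(C)=C\CO)[C@H]2[C@](O1)(C(C)C)C[C@@H](O[Si](C)(C)C(C)(C)C)[C@@H]2C | intermediate
11 | acetonide diol (10 without the silyl group; free 2β-hydroxyl and 10-hydroxyl) | CC1(C)O[C@@H](C/C(C)=C\CO)[C@H]2[C@](O1)(C(C)C)C[C@@H](O)[C@@H]2C | intermediate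
12 | acetonide keto enal (C2 ketone; C10 (Z)-enal; 1α-methyl) | CC1(C)O[C@@H](C/C(C)=C\C=O)[C@H]2[C@](O1)(C(C)C)CC(=O)[C@@H]2C | intermediate
13 | 1-bromo derivative of 12 (tertiary α-bromo ketone; C1 configuration not controlled) | CC1(C)O[C@@H](C/C(C)=C\C=O)[C@H]2[C@](O1)(C(C)C)CC(=O)C2(C)Br | intermediate
14 | samarium enolate (C1=C2; O–SmI2) of 12 | CC1(C)O[C@@H](C/C(C)=C\C=O)[C@H]2[C@](O1)(C(C)C)CC(O[Sm](I)I)=C2C | intermediate
15 | (1R,4R,5S,6S,10S)-10-hydroxy-4,6-(isopropylidenedioxy)dauc-8-en-2-one (cis-fused; 10-hydroxyl trans to the C1 methyl) | CC1(C)O[C@H]2CC(C)=C[C@H](O)[C@@]3(C)[C@@H]2[C@](O1)(C(C)C)CC3=O | intermediate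
16 | (1R,4R,5S,6S,10S)-4,6,10-trihydroxydauc-8-en-2-one | O[C@H]1CC(C)=C[C@H](O)[C@@]2(C)[C@@H]1[C@](O)(C(C)C)CC2=O | intermediate
17 | (1R,4R,5S,6S,8S,9R,10R)-8,9-epoxy-4,6,10-trihydroxydaucan-2-one | O[C@H]1C[C@]2(C)O[C@@H]2[C@H](O)[C@@]2(C)[C@@H]1[C@](O)(C(C)C)CC2=O | intermediate
18 | angelic acid, (Z)-2-methylbut-2-enoic acid | C/C=C(/C)C(=O)O | starting material
19 | angelic 2,4,6-trichlorobenzoic anhydride | C/C=C(/C)C(=O)OC(=O)c1c(Cl)cc(Cl)cc1Cl | intermediate
20 | (1R,4R,5S,6S,8S,9R,10R)-8,9-epoxy-4-hydroxy-2-oxodaucane-6,10-diyl bis[(Z)-2-methylbut-2-enoate] | C/C=C(/C)C(=O)O[C@H]1C[C@]2(C)O[C@@H]2[C@H](OC(=O)/C(C)=C\C)[C@@]2(C)[C@@H]1[C@](O)(C(C)C)CC2=O | intermediate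
21 | (1S,2S,4R,5S,6S,8S,9R,10R)-8,9-epoxy-2,4-dihydroxydaucane-6,10-diyl bis[(Z)-2-methylbut-2-enoate], CNP0265715.3 | C/C=C(/C)C(=O)O[C@H]1C[C@]2(C)O[C@@H]2[C@H](OC(=O)/C(C)=C\C)[C@@]2(C)[C@@H]1[C@](O)(C(C)C)C[C@@H]2O | target

Total step count: 15 steps.
Longest linear sequence: 15 steps (1 → 2 → 5 → … → 21); 14 steps counted from 3.

Steps most likely to fail

Step 11 (key step). What may go wrong: the samarium enolate is quenched by proton transfer or reduced further before it reaches C10, or the addition shows poor facial selectivity at C10. The fallback sets out from 13 and comes back at 15. Reductive silylation of 13 with zinc dust and Me3SiCl (TMEDA, Et2O, 0 °C) should give regiospecifically the C1=C2 trimethylsilyl enol ether F1. An intramolecular Mukaiyama aldol addition of F1 to the enal (BF3·OEt2, CH2Cl2, −78 °C, then aqueous work-up) would then close the ring through an open transition state and give 15.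

Step 10. What may go wrong: enolisation towards C3 puts the bromine on the wrong carbon, or acid released during the bromination isomerises the (Z)-enal or opens the acetonide. The fallback sets out from 11 and comes back at 13; it keeps the enal masked and introduces bromine through a silyl enol ether under non-acidic conditions. Selective silylation of the primary allylic hydroxyl of 11 (t-BuMe2SiCl, imidazole) gives the 10-O-silyl ether F2, and Dess–Martin oxidation gives ketone F3. Me3SiOTf/Et3N (CH2Cl2, 0 °C, equilibrating) should give the more substituted C1=C2 silyl enol ether F4, whose regiochemistry can be checked before NBS (THF, −78 °C) converts it into bromo ketone F5. HF·pyridine then frees the allylic alcohol F6, and MnO2 oxidation gives 13.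

Step 14. What may go wrong: isomerisation of the angeloyl to the tigloyl group, incomplete acylation of the neopentyl C10 hydroxyl so that only one of the two esters forms, or loss of the C4 hydroxyl β to the ketone on prolonged heating with base. The fallback sets out from 17 and comes back at 20; it builds the Z double bonds on the esters instead of carrying them in. Esterification of both secondary hydroxyls of 17 with two equivalents of 2-[bis(2,2,2-trifluoroethoxy)phosphoryl]propanoic acid (N,N'-diisopropylcarbodiimide, DMAP cat., CH2Cl2, rt) gives bis-phosphonate F7. A double Still–Gennari olefination of F7 with two equivalents of acetaldehyde (KN(SiMe3)2, 18-crown-6, THF, −78 °C) should then give the two (Z)-2-methylbut-2-enoates of 20.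

Further compounds
F1 | step 11 | trimethylsilyl enol ether (C1=C2) of 12 | CC1(C)O[C@@H](C/C(C)=C\C=O)[C@H]2[C@](O1)(C(C)C)CC(O[Si](C)(C)C)=C2C
F2 | step 10 | 10-O-(tert-butyldimethylsilyl) ether of 11 | CC1(C)O[C@@H](C/C(C)=C\CO[Si](C)(C)C(C)(C)C)[C@H]2[C@](O1)(C(C)C)C[C@@H](O)[C@@H]2C
F3 | step 10 | C2 ketone of F2 | CC1(C)O[C@@H](C/C(C)=C\CO[Si](C)(C)C(C)(C)C)[C@H]2[C@](O1)(C(C)C)CC(=O)[C@@H]2C
F4 | step 10 | trimethylsilyl enol ether (C1=C2) of F3 | CC1(C)O[C@@H](C/C(C)=C\CO[Si](C)(C)C(C)(C)C)[C@H]2[C@](O1)(C(C)C)CC(O[Si](C)(C)C)=C2C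
F5 | step 10 | 1-bromo ketone with 10-O-silyl ether | CC1(C)O[C@@H](C/C(C)=C\CO[Si](C)(C)C(C)(C)C)[C@H]2[C@](O1)(C(C)C)CC(=O)C2(C)Br
F6 | step 10 | 1-bromo ketone with free allylic 10-hydroxyl | CC1(C)O[C@@H](C/C(C)=C\CO)[C@H]2[C@](O1)(C(C)C)CC(=O)C2(C)Br
F7 | step 14 | 6,10-bis{2-[bis(2,2,2-trifluoroethoxy)phosphoryl]propanoate} of 17 | CC(P(=O)(OCC(F)(F)F)OCC(F)(F)F)C(=O)O[C@H]1C[C@]2(C)O[C@@H]2[C@H](OC(=O)C(C)P(=O)(OCC(F)(F)F)OCC(F)(F)F)[C@@]2(C)[C@@H]1[C@](O)(C(C)C)CC2=O
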